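The trap in this flask is to take the smaller charge for the yield.

| flask | Sbt | Ptn | time |
|---|---|---|---|
| epsilon | 80.0 mM | 88.0 mM |  |
| delta | 40.0 mM | 48.0 mM |  |
| eta | 120 mM | 88.0 mM |  |
| alpha | 200 mM | 88.0 mM | 8.3 min |

| epsilon run: time / min | epsilon run: [Pdt] / mM | delta run: time / min | delta run: [Pdt] / mM | eta run: time / min | eta run: [Pdt] / mM |
|---|---|---|---|---|---|
| 1.2 | 12.76 | 1.2 | 4.54 | 1.2 | 17.87 |
| 2.4 | 24.39 | 2.4 | 10.27 | 2.4 | 33.81 |
| 3.6 | 32.25 | 3.6 | 14.44 | 3.6 | 44.68 |
| 4.7 | 37.10 | 4.7 | 16.81 | 4.7 | 51.35 |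
| 5.9 | 41.20 | 5.9 | 18.87 | 5.9 | 55.69 |
| 7.1 | 43.42 | 7.1 | 20.26 | 7.1 | 58.72 |
| 8.3 | 44.85 | 8.3 | 21.38 | 8.3 | 60.12 |

(scatter of a reading: 0.2 mM)

1. the power of [Ptn] that the first rate follows, about the charge of the epsilon run; measure it at two percent of Sbt made into Pdt
2. the power of [Sbt] that the first rate follows, about the charge of the epsilon run; measure it at two percent of Sbt made into Pdt (one fixed amount of Pdt, the same in the runs compared)
3. Pdt in the alpha run at 8.3 min, as a share of the Sbt charged

- Overall: Sbt + Ptn -> Pdt.
- Constant volume, constant temperature.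
- "The second partner" is Ptn.
- An order is taken over about fifteen percent of the charge, up and down.

1. The bench rule says Pdt stops at the limiting reagent, the smaller charge. In the alpha run that is Ptn, so the rule allows 44.0% of the Sbt charged.

2. The rule gives a bound, not a reading. The eta run also has Ptn as its limiting reagent, yet at 8.3 min its cPdt is 60.12 mM, a fraction 0.683 of its Ptn charge.

3. So I divide the rate of Pdt by the cPtn still there, counting each Pdt as one Ptn spent. Summed over a run, this is the logarithm of the Ptn charge over the cPtn left, and flasks read at one time can be compared without the clock. Per Sbt charged, the eta run gives 9.58 M⁻¹ and the epsilon run 8.91 M⁻¹. Their ratio is 1.08, while their Sbt charges stand at 1.50 to one. I carry this spend E, the logarithm of the Ptn fall per Sbt charged.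

4. The alpha run has the Ptn charge of the eta run. With the eta value, my reckoned share of Ptn left is 0.147, so Pdt comes to 37.5% of the Sbt charged, under the ceiling.

5. The forecast gives 0.5 (0.15 to 1) for the power of cPtn, 0.9 (0.65 to 1.1) for the power of cSbt, and 36% (33.5% to 38.5%) for the share. It says “All runs stall well short of full conversion”. My share is higher than its share.

6. The flask gives 0.41 for the power of cPtn, 0.67 for the power of cSbt, and 37.4% for the share. Both forecast orders are higher than these; its share lies within its range.

    Sbt → Imd (0.2298 min⁻¹)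
    Imd + Ptn → Pdt (34.86 M⁻¹ min⁻¹)
    Imd → Ofp (0.3786 min⁻¹)
    2 Sbt → X (0.4170 M⁻¹ min⁻¹)
    Pdt → J (0.02154 min⁻¹)

The alpha run now reads E = 9.50 M⁻¹, against 9.58 M⁻¹ from the eta run. The delta run, with both charges lower (40.0 mM of Sbt, 48.0 mM of Ptn), reads higher, 14.7 M⁻¹. E counts each Pdt as one Ptn spent, yet Pdt in the alpha run is lost onward: without the path from Pdt to J the share is 42.5% instead of 37.4%, and that higher share is 96.6% of the Ptn charge.

Readings and results are calculated on assumed constants; scatter was added.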